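# Synthesis design for (S)-2-methyl-2-{(E)-4-methyl-6-[(S)-2,6,6-trimethylcyclohex-2-en-1-yl]hex-3-en-1-yl}-2H-chromen-6-ol (28)

## The problem

The target 28 is a 2,2-disubstituted 2H-chromen-6-ol. Its pyran ring is fused to the benzene ring at C4a–C8a, and C2 carries a methyl group and a chain that runs through an (E)-trisubstituted alkene to ring A, a 2,6,6-trimethylcyclohex-2-en-1-yl group. There are two stereocentres, the fully substituted ether carbon C2 (S) and the ring A methine (S). They lie seven bonds apart across a flexible chain, so neither can steer the other: each must be set by a reagent-controlled or stereospecific step on its own fragment, and the chain alkene geometry must be fixed independently. C2 is at once tertiary, allylic and an aryl ether carbon, so acid can ionise the C2–O1 bond and heat or light can open the pyran to an ortho-quinone methide; either event would erase its configuration. The free 4-alkoxyphenol is oxidised easily under base and air, and the ring A alkene migrates to the tetrasubstituted position under acid, which rules out strongly acidic steps once ring A is in place. The feature that invites the key step is the pattern of the benzo ring: O1 on C8a and the hydroxyl on C6 are para, C5, C7 and C8 carry hydrogen, and C4a is tied back to C2 through the cis C3=C4 bond. This is the pattern left when an alkyne adds across the 2,5-positions of a furan bearing an alkoxy group on C2 and the oxygen bridge opens toward that alkoxy group, so that the furan oxygen ends as the C6 hydroxyl.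

## Retrosynthesis

**28 to 26.** Bonds C4a–C8a and C5–C6 are cut together, and the C6 hydroxyl is read as a former furan oxygen. This removes both rings of the chromene at once and leads to acid 26, an acyclic ether between a furan and a Z-enynol. Cutting only C4–C4a or only O1–C8a would need a pre-formed, protected hydroquinone ring; the double cut needs none and frees the phenol unprotected. The forward reaction must be an intramolecular [4+2] addition of an unactivated terminal alkyne to an alkoxyfuran, passing through the oxa-bridged adduct 27. The carboxyl group on the furan carbon that becomes C6 is kept on purpose. It is the activating group through which the ether is made. Its removal beforehand would need 120 °C or more, where the enyne ether would already be reacting. On bridge opening it leaves as CO2 in place of a proton, so no separate decarboxylation is needed.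

**26 to 25 to 23 + 24.** The furan C–O1 bond is cut next. A tertiary alkoxide cannot be joined to an unactivated furan, but displacement of nitrite from furoate 24 is an addition–elimination that never touches the C2–O bond, so the configuration of carbinol 23 passes through unchanged. Saponification of ester 25 gives 26 and removes the alkynylsilane in the same operation. The forward reaction needs the hindered alkoxide of 23 to attack C5 of 24 faster than the ester carbonyl or its own enyne.

**23 to 21 + 22, 21 to 20 to 19.** The sp2–sp bond C4–C4a is cut by a Sonogashira coupling of (Z)-iodoalkene 21 with silylacetylene 22. The Z geometry comes from diimide reduction of iodoalkyne 20, made from terminal alkynol 19. Adding a preformed Z-enyne nucleophile to a methyl ketone would give no control at C2; this sequence reduces the enyne to a plain alkyne on a carbinol whose configuration is already secured. The cis-reduction must spare both trisubstituted alkenes and the C–I bond.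

**19 to 17 to 14 + 12, 14 from 13.** The C2–CH2 bond to the chain is cut by lithiation–borylation. Carbamate 14, from commercial (R)-alkynol 13, is lithiated and trapped with boronate 12 (via 15 and 16); 1,2-shift gives tertiary boronic ester 17, and oxidation gives 19 (via 18). Asymmetric alkynylation of a methyl ketone with two similar alkyl arms is the neighbouring option and is unreliable; here the configuration is bought with 13 and carried by stereospecific steps. The cut is convergent: a four-carbon piece and the whole ring A chain. The lithiated carbamate must hold its configuration until trapped.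

**12 to 11 to 10 to 7.** The C–B bond of 12 comes from iodide 11 and alcohol 10. In 10 the methyl–carbon bond and the CH–CH2 bond flanking the alkene are cut back to terminal alkyne 7: syn methylalumination (via 8), then hydroxyethylation of the alanate 9. Olefination of a methyl ketone would give E/Z mixtures, whereas syn carbometallation fixes the E geometry by mechanism. The carboalumination must ignore the ring A alkene.

**7 to 6 to 5 to 4 to 2 to 1.** Alkyne 7 comes from iodide 6 and acetylide; 6 from alcohol 5; 5 from ester 4. The bond between the ring A methine and its CH2 group is cut by a [3,3] shift: 4 arises from allylic alcohol 2 through ketene acetal 3, and 2 from commercial enone 1 by enantioselective reduction. This relays an easily set carbinol centre to the hindered methine beside the quaternary carbon, where direct conjugate addition would struggle. The shift must form a bond next to the gem-dimethyl carbon; its suprafacial course gives the (S) methine.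

## Roads not taken

**Alternative 1:** Cut C4–C4a only. The 4-silyloxyphenyl ether of a tertiary propargylic carbinol, (S)-tert-butyldimethyl({3-methyl-3-[4-(triisopropylsilyloxy)phenoxy]pent-4-yn-1-yl}oxy)silane A2, is treated with the monovalent gold complex Ph3PAuNTf2. The arene carbon ortho to O1 attacks the terminal alkyne carbon 6-endo, giving (S)-2-[2-(tert-butyldimethylsilyloxy)ethyl]-2-methyl-6-(triisopropylsilyloxy)-2H-chromene A1.
- Merits: a known reaction class at room temperature; the C2–O bond is untouched, and there is no thermal threat to the chromene.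
- Weak points: the hydroquinone must be bought and protected. A2 needs O-arylation of a tertiary propargylic alkoxide with retention, since copper-catalysed propargylic substitution would pass through an achiral allenylidene. Cationic gold would also engage the 1,6-enyne formed by the alkyne and the chain alkene, so the chain cannot be present; hence the truncated arm in A1 and further steps (deprotection, oxidation, E-selective chain attachment).
- Comparison: for the ring-forming event itself this road is safer than the chosen one. The chosen plan sets against it a ring closure with the full chain in place, no phenol protecting group, and both rings formed in one operation.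

**Alternative 2:** Cut the two bonds flanking the central C5 unit of the chain. The chloride of (E)-4-chloro-3-methylbut-2-en-1-yl acetate A4 is displaced by lithiated (S)-α-cyclogeranyl phenyl sulfone A5. In the same pot Pd(PPh3)4 (zerovalent palladium) and a β-keto ester sodium enolate replace the allylic acetate, giving methyl (E)-2-acetyl-5-methyl-7-(phenylsulfonyl)-7-[(S)-2,6,6-trimethylcyclohex-2-en-1-yl]hept-4-enoate A3.
- Merits: three components in one flask; the E alkene is bought with A4; the chain is assembled in far fewer steps than the eight that lead to boronate 12. In chain economy this road is better.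
- Weak points: it needs enantiopure A5 and a later reductive desulfonylation. After decarboxylation it ends at methyl ketone (E)-6-methyl-8-[(S)-2,6,6-trimethylcyclohex-2-en-1-yl]oct-5-en-2-one A6. C2 would then have to be set by addition to a ketone whose two alkyl arms are nearly alike, and the chromene is not addressed.
- Comparison: the chosen plan pays for its longer chain synthesis with a stereospecific construction of C2, which needs a boronate and not a ketone.

**Alternative 3:** Cut the ring A bond between the C(CH3)2 carbon and the methine. Geranyl phenyl sulfone A7 is protonated at its terminal alkene by SnCl4 bound to a single-enantiomer 2-alkoxy-2'-hydroxy-1,1'-binaphthyl. The sulfone-bearing alkene attacks the tertiary cation 6-endo and proton loss gives A5.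
- Merits: ring A and its stereocentre in one step from an achiral geraniol derivative, with a sulfone handle suited to alternative 2. If it ran cleanly it would be shorter than steps 1 and 2 of the chosen plan.
- Weak points: the attacking alkene is deactivated by the allylic sulfone. Termination by proton loss can give the α, β and γ alkene isomers. Facial control by a stoichiometric chiral acid is least secure when no strong internal nucleophile ends the cyclisation.
- Comparison: the chosen plan sets against it a catalytic ketone reduction of predictable sense and a [3,3] shift that fixes alkene position and configuration together. Like alternative 2, this road leaves C2 and the chromene unsolved.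

Key step: step 17

Remark on the chemistry: compounds 1, 13, 22 and 24 are taken as commercial; the oxa-bridged intermediate 27 is written without bridgehead descriptors because both bridgehead diastereomers open to the same arene.

Step 1
Reactants: 1 2,4,4-trimethylcyclohex-2-en-1-one
Product: 2 (R)-2,4,4-trimethylcyclohex-2-en-1-ol
Conditions: (S)-1-methyl-3,3-diphenyltetrahydro-1H,3H-pyrrolo[1,2-c][1,3,2]oxazaborole (10 mol%), BH3·SMe2, THF, −20 °C; MeOH
Reagents that add atoms: none
Why: Corey–Bakshi–Shibata reduction; the ketone should bind the catalyst boron anti to its larger α-methylalkenyl arm, so hydride from the nitrogen-bound borane reaches one carbonyl face and sets the carbinol as (R), as for other 2-substituted cyclohexenones.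

Step 2
Reactants: 2 (R)-2,4,4-trimethylcyclohex-2-en-1-ol
Product: 4 ethyl 2-[(S)-2,6,6-trimethylcyclohex-2-en-1-yl]acetate, via ketene acetal 3 (not isolated)
Conditions: MeC(OEt)3 (6 equiv), EtCO2H (5 mol%), 140 °C, EtOH distilled off
Reagents that add atoms: triethyl orthoacetate, CC(OCC)(OCC)OCC
Why: Johnson–Claisen rearrangement; the [3,3] shift is suprafacial, so the new C–C bond forms on the ring face that carried oxygen. The (R) carbinol centre is thereby relayed into the (S) ring A methine, and the alkene moves to the 2,3-position of ring A.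

Step 3
Reactants: 4 ethyl 2-[(S)-2,6,6-trimethylcyclohex-2-en-1-yl]acetate
Product: 5 2-[(S)-2,6,6-trimethylcyclohex-2-en-1-yl]ethan-1-ol
Conditions: LiAlH4, Et2O, 0 °C
Reagents that add atoms: none
Why: hydride reduction of an ester to the primary alcohol; the methine stereocentre is not enolisable under these conditions and is untouched.

Step 4
Reactants: 5 2-[(S)-2,6,6-trimethylcyclohex-2-en-1-yl]ethan-1-ol
Product: 6 (S)-6-(2-iodoethyl)-1,5,5-trimethylcyclohex-1-ene
Conditions: I2, PPh3, imidazole, CH2Cl2, 0 °C to rt
Reagents that add atoms: iodine, II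
Why: Appel-type (Garegg–Samuelsson) iodination of a primary alcohol; the buffered, non-acidic medium leaves the ring A alkene in place.

Step 5
Reactants: 6 (S)-6-(2-iodoethyl)-1,5,5-trimethylcyclohex-1-ene
Product: 7 (S)-6-(but-3-yn-1-yl)-1,5,5-trimethylcyclohex-1-ene
Conditions: LiC≡CH·H2NCH2CH2NH2, DMSO, rt
Reagents that add atoms: lithium acetylide (ethylenediamine complex), [Li+].[C-]#C
Why: SN2 alkylation of acetylide by an unhindered primary iodide; the branching sits two carbons away, so substitution should outrun elimination.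

Step 6
Reactants: 7 (S)-6-(but-3-yn-1-yl)-1,5,5-trimethylcyclohex-1-ene
Product: 10 (E)-4-methyl-6-[(S)-2,6,6-trimethylcyclohex-2-en-1-yl]hex-3-en-1-ol, via alkenylalane 8 (not isolated), via lithium alanate 9 (not isolated)
Conditions: Me3Al (2 equiv), Cp2ZrCl2 (20 mol%), CH2Cl2, 0 °C to rt; volatiles removed, THF; nBuLi, −78 °C; oxirane, −78 °C to rt
Reagents that add atoms: trimethylaluminium, C[Al](C)C; oxirane, C1CO1
Why: Negishi zirconium-catalysed carboalumination adds methyl and aluminium syn across the terminal alkyne, methyl to the internal carbon, which fixes the E geometry by mechanism; the alanate then opens oxirane with retention at the alkenyl carbon. Trisubstituted alkenes do not carboaluminate under these conditions.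

Step 7
Reactants: 10 (E)-4-methyl-6-[(S)-2,6,6-trimethylcyclohex-2-en-1-yl]hex-3-en-1-ol
Product: 11 (S)-6-[(E)-6-iodo-3-methylhex-3-en-1-yl]-1,5,5-trimethylcyclohex-1-ene
Conditions: I2, PPh3, imidazole, CH2Cl2, 0 °C
Reagents that add atoms: iodine, II
Why: Appel-type iodination of a primary homoallylic alcohol under buffered conditions; neither alkene is affected.

Step 8
Reactants: 11 (S)-6-[(E)-6-iodo-3-methylhex-3-en-1-yl]-1,5,5-trimethylcyclohex-1-ene
Product: 12 4,4,5,5-tetramethyl-2-{(E)-4-methyl-6-[(S)-2,6,6-trimethylcyclohex-2-en-1-yl]hex-3-en-1-yl}-1,3,2-dioxaborolane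
Conditions: B2pin2, CuI (10 mol%), PPh3 (13 mol%), LiOMe, DMF, rt
Reagents that add atoms: bis(pinacolato)diboron, CC1(C)OB(OC1(C)C)B1OC(C)(C)C(C)(C)O1
Why: copper-catalysed borylation of a primary alkyl iodide with a diboron reagent; the conditions are mild and basic, and a homoallylic radical or copper species has no favourable cyclisation, so the E alkene is kept.

Step 9
Reactants: 13 (R)-4-(trimethylsilyl)but-3-yn-2-ol
Product: 14 (R)-4-(trimethylsilyl)but-3-yn-2-yl N,N-diisopropylcarbamate
Conditions: iPr2NCOCl, Et3N, 4-(dimethylamino)pyridine (10 mol%), CH2Cl2, reflux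
Reagents that add atoms: N,N-diisopropylcarbamoyl chloride, CC(C)N(C(C)C)C(Cl)=O
Why: O-carbamoylation; the C–O bond at the stereocentre is not broken, so (R) is retained, and the hindered carbamate later serves as directing group for lithiation and as leaving group.

Step 10
Reactants: 14 (R)-4-(trimethylsilyl)but-3-yn-2-yl N,N-diisopropylcarbamate; 12 4,4,5,5-tetramethyl-2-{(E)-4-methyl-6-[(S)-2,6,6-trimethylcyclohex-2-en-1-yl]hex-3-en-1-yl}-1,3,2-dioxaborolane
Product: 17 2-{(3R,6E)-3,7-dimethyl-1-(trimethylsilyl)-9-[(S)-2,6,6-trimethylcyclohex-2-en-1-yl]non-6-en-1-yn-3-yl}-4,4,5,5-tetramethyl-1,3,2-dioxaborolane, via lithiated carbamate 15 (not isolated), via boronate complex 16 (not isolated)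
Conditions: sBuLi, Me2NCH2CH2NMe2, Et2O, −78 °C; then 12, −78 °C; then warm to rt
Reagents that add atoms: none
Why: lithiation–borylation of a secondary propargylic carbamate; deprotonation next to oxygen and trapping by the boronic ester both proceed with retention, and the chain carbon then shifts from boron to carbon anti to the departing carbamate (inversion at carbon). The configuration of 13 is thus transferred stereospecifically to the fully substituted carbon.

Step 11
Reactants: 17 2-{(3R,6E)-3,7-dimethyl-1-(trimethylsilyl)-9-[(S)-2,6,6-trimethylcyclohex-2-en-1-yl]non-6-en-1-yn-3-yl}-4,4,5,5-tetramethyl-1,3,2-dioxaborolane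
Product: 19 (3S,6E)-3,7-dimethyl-9-[(S)-2,6,6-trimethylcyclohex-2-en-1-yl]non-6-en-1-yn-3-ol, via silyl alkynol 18 (not isolated)
Conditions: H2O2, NaOH, THF/H2O, 0 °C; then K2CO3, MeOH, rt
Reagents that add atoms: hydrogen peroxide, OO
Why: oxidation of the C–B bond with retention (1,2-shift from boron to oxygen), then methoxide-mediated cleavage of the alkynyl C–Si bond. Overall the hydrogen of 13 has been replaced by the chain with retention, which gives the (S) carbinol; basic peroxide does not epoxidise unactivated alkenes.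

Step 12
Reactants: 19 (3S,6E)-3,7-dimethyl-9-[(S)-2,6,6-trimethylcyclohex-2-en-1-yl]non-6-en-1-yn-3-ol
Product: 20 (3S,6E)-1-iodo-3,7-dimethyl-9-[(S)-2,6,6-trimethylcyclohex-2-en-1-yl]non-6-en-1-yn-3-ol
Conditions: nBuLi (2.1 equiv), THF, −78 °C; I2 (1.0 equiv), −78 °C; Na2S2O3
Reagents that add atoms: iodine, II
Why: iodination of a lithium acetylide; with one equivalent of iodine at −78 °C the acetylide should react far faster than any iodoetherification of the chain alkene by the alkoxide, which is the reason for choosing the anionic protocol over an electrophilic one.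

Step 13
Reactants: 20 (3S,6E)-1-iodo-3,7-dimethyl-9-[(S)-2,6,6-trimethylcyclohex-2-en-1-yl]non-6-en-1-yn-3-ol
Product: 21 (1Z,3S,6E)-1-iodo-3,7-dimethyl-9-[(S)-2,6,6-trimethylcyclohex-2-en-1-yl]nona-1,6-dien-3-ol
Conditions: 2-nitrobenzenesulfonylhydrazide, Et3N, THF/iPrOH, rt
Reagents that add atoms: none
Why: diimide, released from the sulfonylhydrazide by base, transfers two hydrogens suprafacially to the iodoalkyne and gives the (Z)-iodoalkene. Diimide leaves trisubstituted alkenes alone and, unlike catalytic hydrogenation, does not cleave the C–I bond.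

Step 14
Reactants: 21 (1Z,3S,6E)-1-iodo-3,7-dimethyl-9-[(S)-2,6,6-trimethylcyclohex-2-en-1-yl]nona-1,6-dien-3-ol; 22 ethynyltrimethylsilane
Product: 23 (3Z,5S,8E)-5,9-dimethyl-1-(trimethylsilyl)-11-[(S)-2,6,6-trimethylcyclohex-2-en-1-yl]undeca-3,8-dien-1-yn-5-ol
Conditions: Pd(PPh3)4 (5 mol%), CuI (10 mol%), Et3N, THF, rt
Reagents that add atoms: none
Why: Sonogashira coupling; oxidative addition of the alkenyl iodide to zerovalent palladium and reductive elimination both retain the Z geometry, and the free tertiary alcohol is tolerated at room temperature.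

Step 15
Reactants: 23 (3Z,5S,8E)-5,9-dimethyl-1-(trimethylsilyl)-11-[(S)-2,6,6-trimethylcyclohex-2-en-1-yl]undeca-3,8-dien-1-yn-5-ol; 24 methyl 5-nitrofuran-2-carboxylate
Product: 25 methyl 5-({(3Z,5S,8E)-5,9-dimethyl-1-(trimethylsilyl)-11-[(S)-2,6,6-trimethylcyclohex-2-en-1-yl]undeca-3,8-dien-1-yn-5-yl}oxy)furan-2-carboxylate
Conditions: KN(SiMe3)2 (1.05 equiv), THF, −78 °C; then 24, THF/DMF, −78 to −20 °C
Reagents that add atoms: none
Why: nucleophilic aromatic substitution (addition–elimination) at C5 of the nitrofuroate, where the ester stabilises the anionic adduct and nitrite leaves; alkoxides are established nucleophiles for this displacement. The C–O bond of the stereocentre is never broken, so (S) is retained, and the low temperature is meant to keep the alkoxide from adding to its own enyne.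

Step 16
Reactants: 25 methyl 5-({(3Z,5S,8E)-5,9-dimethyl-1-(trimethylsilyl)-11-[(S)-2,6,6-trimethylcyclohex-2-en-1-yl]undeca-3,8-dien-1-yn-5-yl}oxy)furan-2-carboxylate
Product: 26 5-({(3Z,5S,8E)-5,9-dimethyl-11-[(S)-2,6,6-trimethylcyclohex-2-en-1-yl]undeca-3,8-dien-1-yn-5-yl}oxy)furan-2-carboxylic acid
Conditions: LiOH, THF/MeOH/H2O, 0 °C to rt; cold dilute HCl to pH 4–5
Reagents that add atoms: lithium hydroxide, [Li+].[OH-]
Why: saponification of the methyl ester; the same basic methanolic medium cleaves the alkynyl C–Si bond, so the terminal alkyne needed for the cycloaddition is freed without a separate step. The push–pull furoate is far less acid-sensitive than a bare alkoxyfuran and should survive the brief, cold acidification.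

Step 17
Reactants: 26 5-({(3Z,5S,8E)-5,9-dimethyl-11-[(S)-2,6,6-trimethylcyclohex-2-en-1-yl]undeca-3,8-dien-1-yn-5-yl}oxy)furan-2-carboxylic acid
Product: 28 (S)-2-methyl-2-{(E)-4-methyl-6-[(S)-2,6,6-trimethylcyclohex-2-en-1-yl]hex-3-en-1-yl}-2H-chromen-6-ol, via oxa-bridged cycloadduct 27 (not isolated)
Conditions: iPr2NEt (1.5 equiv), 2,6-di-tert-butyl-4-methylphenol (5 mol%), degassed toluene (0.01 M), 110 °C, sealed tube, dark; aq NH4Cl
Reagents that add atoms: none
Why: Proposed new method: as its ammonium carboxylate, 26 is expected to undergo intramolecular [4+2] addition of the terminal alkyne across furan C2 and C5 (bonds C4a–C8a and C5–C6) to give the 7-oxanorbornadiene 27; the lone pair of O1 then breaks the bridge bond at C8a, and the resulting oxido-cyclohexadienyl cation aromatises by losing CO2 from C6 in place of a proton, so that the furan oxygen ends as the free C6 hydroxyl of 28. The closest known reaction types are the intermolecular addition of 2-alkoxyfurans to alkynes with opening to 4-alkoxyphenols, and the intramolecular Diels–Alder reaction of 5-amino-2-furoates and 2-amidofurans with unactivated tethered π-bonds followed by ring opening; new here are the alkoxyfuran with an unactivated enyne and the carboxylate as departing group. The pyran ring closes as part of the cycloaddition through the four-atom tether O1–C2–C3=C4 (bond C4a–C8a), and the carbocycle closes by the second σ-bond of the same event (C5–C6) and becomes benzenoid on bridge opening. No lasting stereocentre is formed: the bridgeheads of 27 are transient, and C2 keeps its configuration because none of its four bonds is involved. The step needs periselectivity for [4+2] over the [3,3] shift of the allyl furyl ether; this should be helped by the Z-enyne holding C4a within reach of furan C2, by the cis-ethynyl group encumbering the allyl terminus that a [3,3] shift would have to bond, and by the push–pull furoate being a poorer ketene-acetal partner than a bare alkoxyfuran. Regiochemistry is fixed by the tether and the direction of bridge opening by O1 on the bridgehead. The amine keeps the medium non-acidic so that the tertiary allylic ether is not ionised, and the lowest effective temperature is used so that the chromene does not open electrocyclically.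

## Compound list

1 | 2,4,4-trimethylcyclohex-2-en-1-one | CC1=CC(C)(C)CCC1=O | starting material
2 | (R)-2,4,4-trimethylcyclohex-2-en-1-ol | CC1=CC(C)(C)CC[C@H]1O | intermediate
3 | (R)-6-[(1-ethoxyethenyl)oxy]-1,3,3-trimethylcyclohex-1-ene (mixed ketene acetal) | CC1=CC(C)(C)CC[C@H]1OC(=C)OCC | intermediate (not isolated)
4 | ethyl 2-[(S)-2,6,6-trimethylcyclohex-2-en-1-yl]acetate | CC1=CCCC(C)(C)[C@@H]1CC(=O)OCC | intermediate
5 | 2-[(S)-2,6,6-trimethylcyclohex-2-en-1-yl]ethan-1-ol | CC1=CCCC(C)(C)[C@@H]1CCO | intermediate
6 | (S)-6-(2-iodoethyl)-1,5,5-trimethylcyclohex-1-ene | CC1=CCCC(C)(C)[C@@H]1CCI | intermediate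
7 | (S)-6-(but-3-yn-1-yl)-1,5,5-trimethylcyclohex-1-ene | CC1=CCCC(C)(C)[C@@H]1CCC#C | intermediate
8 | dimethyl{(E)-2-methyl-4-[(S)-2,6,6-trimethylcyclohex-2-en-1-yl]but-1-en-1-yl}alane | CC1=CCCC(C)(C)[C@@H]1CC/C(C)=C/[Al](C)C | intermediate (not isolated)
9 | lithium butyl(dimethyl){(E)-2-methyl-4-[(S)-2,6,6-trimethylcyclohex-2-en-1-yl]but-1-en-1-yl}alanate | CC1=CCCC(C)(C)[C@@H]1CC/C(C)=C/[Al-](C)(C)CCCC.[Li+] | intermediate (not isolated)
10 | (E)-4-methyl-6-[(S)-2,6,6-trimethylcyclohex-2-en-1-yl]hex-3-en-1-ol | CC1=CCCC(C)(C)[C@@H]1CC/C(C)=C/CCO | intermediate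
11 | (S)-6-[(E)-6-iodo-3-methylhex-3-en-1-yl]-1,5,5-trimethylcyclohex-1-ene | CC1=CCCC(C)(C)[C@@H]1CC/C(C)=C/CCI | intermediate
12 | 4,4,5,5-tetramethyl-2-{(E)-4-methyl-6-[(S)-2,6,6-trimethylcyclohex-2-en-1-yl]hex-3-en-1-yl}-1,3,2-dioxaborolane | CC1=CCCC(C)(C)[C@@H]1CC/C(C)=C/CCB1OC(C)(C)C(C)(C)O1 | intermediate
13 | (R)-4-(trimethylsilyl)but-3-yn-2-ol | C[C@@H](O)C#C[Si](C)(C)C | starting material
14 | (R)-4-(trimethylsilyl)but-3-yn-2-yl N,N-diisopropylcarbamate | C[C@@H](OC(=O)N(C(C)C)C(C)C)C#C[Si](C)(C)C | intermediate
15 | (R)-2-lithio-4-(trimethylsilyl)but-3-yn-2-yl N,N-diisopropylcarbamate | C[C@@]([Li])(OC(=O)N(C(C)C)C(C)C)C#C[Si](C)(C)C | intermediate (not isolated)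
16 | lithium {(R)-2-[(diisopropylcarbamoyl)oxy]-4-(trimethylsilyl)but-3-yn-2-yl}{(E)-4-methyl-6-[(S)-2,6,6-trimethylcyclohex-2-en-1-yl]hex-3-en-1-yl}(pinacolato)borate | CC1=CCCC(C)(C)[C@@H]1CC/C(C)=C/CC[B-]1(OC(C)(C)C(C)(C)O1)[C@](C)(OC(=O)N(C(C)C)C(C)C)C#C[Si](C)(C)C.[Li+] | intermediate (not isolated)
17 | 2-{(3R,6E)-3,7-dimethyl-1-(trimethylsilyl)-9-[(S)-2,6,6-trimethylcyclohex-2-en-1-yl]non-6-en-1-yn-3-yl}-4,4,5,5-tetramethyl-1,3,2-dioxaborolane | CC1=CCCC(C)(C)[C@@H]1CC/C(C)=C/CC[C@](C)(B1OC(C)(C)C(C)(C)O1)C#C[Si](C)(C)C | intermediate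
18 | (3S,6E)-3,7-dimethyl-1-(trimethylsilyl)-9-[(S)-2,6,6-trimethylcyclohex-2-en-1-yl]non-6-en-1-yn-3-ol | CC1=CCCC(C)(C)[C@@H]1CC/C(C)=C/CC[C@](C)(O)C#C[Si](C)(C)C | intermediate (not isolated)
19 | (3S,6E)-3,7-dimethyl-9-[(S)-2,6,6-trimethylcyclohex-2-en-1-yl]non-6-en-1-yn-3-ol | CC1=CCCC(C)(C)[C@@H]1CC/C(C)=C/CC[C@](C)(O)C#C | intermediate
20 | (3S,6E)-1-iodo-3,7-dimethyl-9-[(S)-2,6,6-trimethylcyclohex-2-en-1-yl]non-6-en-1-yn-3-ol | CC1=CCCC(C)(C)[C@@H]1CC/C(C)=C/CC[C@](C)(O)C#CI | intermediate
21 | (1Z,3S,6E)-1-iodo-3,7-dimethyl-9-[(S)-2,6,6-trimethylcyclohex-2-en-1-yl]nona-1,6-dien-3-ol | CC1=CCCC(C)(C)[C@@H]1CC/C(C)=C/CC[C@](C)(O)/C=C\I | intermediate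
22 | ethynyltrimethylsilane (trimethylsilylacetylene) | C#C[Si](C)(C)C | starting material
23 | (3Z,5S,8E)-5,9-dimethyl-1-(trimethylsilyl)-11-[(S)-2,6,6-trimethylcyclohex-2-en-1-yl]undeca-3,8-dien-1-yn-5-ol | CC1=CCCC(C)(C)[C@@H]1CC/C(C)=C/CC[C@](C)(O)/C=C\C#C[Si](C)(C)C | intermediate
24 | methyl 5-nitrofuran-2-carboxylate | COC(=O)c1ccc(o1)[N+](=O)[O-] | starting material
25 | methyl 5-({(3Z,5S,8E)-5,9-dimethyl-1-(trimethylsilyl)-11-[(S)-2,6,6-trimethylcyclohex-2-en-1-yl]undeca-3,8-dien-1-yn-5-yl}oxy)furan-2-carboxylate | CC1=CCCC(C)(C)[C@@H]1CC/C(C)=C/CC[C@@](Oc1ccc(o1)C(=O)OC)(C)/C=C\C#C[Si](C)(C)C | intermediate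
26 | 5-({(3Z,5S,8E)-5,9-dimethyl-11-[(S)-2,6,6-trimethylcyclohex-2-en-1-yl]undeca-3,8-dien-1-yn-5-yl}oxy)furan-2-carboxylic acid | CC1=CCCC(C)(C)[C@@H]1CC/C(C)=C/CC[C@@](Oc1ccc(o1)C(=O)O)(C)/C=C\C#C | intermediate
27 | (2S)-6,8a-epoxy-2-methyl-2-{(E)-4-methyl-6-[(S)-2,6,6-trimethylcyclohex-2-en-1-yl]hex-3-en-1-yl}-6,8a-dihydro-2H-chromene-6-carboxylic acid (oxa-bridged cycloadduct, bridgeheads undefined) | CC1=CCCC(C)(C)[C@@H]1CC/C(C)=C/CC[C@@]1(C)C=CC2=CC3(C(=O)O)C=CC2(O1)O3 | intermediate (not isolated)
28 | (S)-2-methyl-2-{(E)-4-methyl-6-[(S)-2,6,6-trimethylcyclohex-2-en-1-yl]hex-3-en-1-yl}-2H-chromen-6-ol | CC1=CCCC(C)(C)[C@@H]1CC/C(C)=C/CC[C@@]1(C)C=Cc2cc(O)ccc2O1 | target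

## Step count and least certain steps

Total: 17 steps. Longest linear sequence: 16 steps (steps 1–8 and 10–17; step 9 is a one-step branch).

**Step 17 (key step, new method).**
- What may go wrong: the tertiary allyl furyl ether may undergo a [3,3] shift to a butenolide faster than the alkyne reaches the furan. Prolonged heating may also let the product open electrocyclically at O1–C2 and reclose, eroding the C2 configuration. Adventitious acid may ionise the C2–O1 bond.
- Fallback (known chemistry, C2–O bond never broken): it sets out from alkynol 19 and returns at 28. Commercially listed 4-bromo-3-iodophenol is silylated (iPr3SiCl, imidazole) to (4-bromo-3-iodophenoxy)triisopropylsilane F1. Sonogashira coupling of 19 with F1 at the iodide [Pd(PPh3)4, CuI, Et3N, rt] should give (3S,6E)-1-[2-bromo-5-(triisopropylsilyloxy)phenyl]-3,7-dimethyl-9-[(S)-2,6,6-trimethylcyclohex-2-en-1-yl]non-6-en-1-yn-3-ol F2. Semi-hydrogenation over Pd/CaCO3 poisoned with Pb(OAc)2 and quinoline gives (1Z,3S,6E)-1-[2-bromo-5-(triisopropylsilyloxy)phenyl]-3,7-dimethyl-9-[(S)-2,6,6-trimethylcyclohex-2-en-1-yl]nona-1,6-dien-3-ol F3. Palladium-catalysed intramolecular aryl etherification of the tertiary alcohol [Pd(OAc)2, 2-(di-tert-butylphosphino)-1,1'-binaphthyl, Cs2CO3, toluene, 80 °C] closes the pyran at O1–C8a to triisopropyl({(S)-2-methyl-2-[(E)-4-methyl-6-[(S)-2,6,6-trimethylcyclohex-2-en-1-yl]hex-3-en-1-yl]-2H-chromen-6-yl}oxy)silane F4. Bu4NF in THF then frees 28.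

**Step 15.**
- What may go wrong: the hindered alkoxide of 23 may add to its own silylalkyne (5-exo closure or silyl transfer), or attack the ester carbonyl of 24 instead of C5.
- Fallback: the ether is made earlier, on the less hindered and enyne-free alkoxide; it sets out from 19 and returns at 25. Treatment of 19 with KN(SiMe3)2 and 24 gives methyl 5-({(3S,6E)-3,7-dimethyl-9-[(S)-2,6,6-trimethylcyclohex-2-en-1-yl]non-6-en-1-yn-3-yl}oxy)furan-2-carboxylate F5. Iodination (N-iodosuccinimide, AgNO3 10 mol%, acetone) gives methyl 5-({(3S,6E)-1-iodo-3,7-dimethyl-9-[(S)-2,6,6-trimethylcyclohex-2-en-1-yl]non-6-en-1-yn-3-yl}oxy)furan-2-carboxylate F6. Diimide reduction as in step 13 gives methyl 5-({(1Z,3S,6E)-1-iodo-3,7-dimethyl-9-[(S)-2,6,6-trimethylcyclohex-2-en-1-yl]nona-1,6-dien-3-yl}oxy)furan-2-carboxylate F7. Sonogashira coupling with 22 as in step 14 gives 25.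

**Step 10.**
- What may go wrong: partial loss of configuration of lithiated carbamate 15 before trapping, or reaction at the alkyne terminus leading to allenyl products.
- Fallback: C2 is set by epoxidation instead; it sets out from iodide 11 and returns at 19. Alkylation of LiC≡CH·H2NCH2CH2NH2 gives (S)-1,5,5-trimethyl-6-[(E)-3-methyloct-3-en-7-yn-1-yl]cyclohex-1-ene F8. Carboalumination (Me3Al, Cp2ZrCl2) and trapping with paraformaldehyde give (2E,6E)-3,7-dimethyl-9-[(S)-2,6,6-trimethylcyclohex-2-en-1-yl]nona-2,6-dien-1-ol F9. Sharpless epoxidation [Ti(OiPr)4, L-(+)-diethyl tartrate, tBuOOH, −20 °C] gives {(2S,3S)-3-methyl-3-[(E)-4-methyl-6-[(S)-2,6,6-trimethylcyclohex-2-en-1-yl]hex-3-en-1-yl]oxiran-2-yl}methanol F10. PPh3 in CCl4 gives (2S,3R)-3-(chloromethyl)-2-methyl-2-[(E)-4-methyl-6-[(S)-2,6,6-trimethylcyclohex-2-en-1-yl]hex-3-en-1-yl]oxirane F11. nBuLi (3 equiv) in THF at −40 °C effects the double elimination to 19 with the tertiary C–O bond intact.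

**Step 6.**
- What may go wrong: slow opening of the epoxide by the alanate, with loss of the alkenyl metal to proton sources.
- Fallback: it sets out from 7 and returns at 10. The alkenylalane is quenched with iodine to (S)-6-[(E)-4-iodo-3-methylbut-3-en-1-yl]-1,5,5-trimethylcyclohex-1-ene F12. Iodine–lithium exchange (tBuLi, Et2O, −78 °C) and opening of oxirane in the presence of BF3·OEt2 give 10.

**Step 2.**
- What may go wrong: acid-catalysed ionisation or dehydration of the allylic alcohol at 140 °C outrunning the hindered shift next to the gem-dimethyl carbon.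
- Fallback: a low-temperature ester enolate rearrangement; it sets out from 2 and returns at 5. Acetylation gives (R)-2,4,4-trimethylcyclohex-2-en-1-yl acetate F13. Ireland–Claisen rearrangement [LiN(iPr)2, Me3SiCl, THF, −78 °C to rt] gives 2-[(S)-2,6,6-trimethylcyclohex-2-en-1-yl]acetic acid F14. LiAlH4 reduces it to 5.

## Further compounds

F1 | step 17 | (4-bromo-3-iodophenoxy)triisopropylsilane | CC(C)[Si](Oc1ccc(Br)c(I)c1)(C(C)C)C(C)C
F2 | step 17 | (3S,6E)-1-[2-bromo-5-(triisopropylsilyloxy)phenyl]-3,7-dimethyl-9-[(S)-2,6,6-trimethylcyclohex-2-en-1-yl]non-6-en-1-yn-3-ol | CC1=CCCC(C)(C)[C@@H]1CC/C(C)=C/CC[C@](C)(O)C#Cc1cc(O[Si](C(C)C)(C(C)C)C(C)C)ccc1Br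
F3 | step 17 | (1Z,3S,6E)-1-[2-bromo-5-(triisopropylsilyloxy)phenyl]-3,7-dimethyl-9-[(S)-2,6,6-trimethylcyclohex-2-en-1-yl]nona-1,6-dien-3-ol | CC1=CCCC(C)(C)[C@@H]1CC/C(C)=C/CC[C@](C)(O)/C=C\c1cc(O[Si](C(C)C)(C(C)C)C(C)C)ccc1Br
F4 | step 17 | triisopropyl({(S)-2-methyl-2-[(E)-4-methyl-6-[(S)-2,6,6-trimethylcyclohex-2-en-1-yl]hex-3-en-1-yl]-2H-chromen-6-yl}oxy)silane | CC1=CCCC(C)(C)[C@@H]1CC/C(C)=C/CC[C@@]1(C)C=Cc2cc(O[Si](C(C)C)(C(C)C)C(C)C)ccc2O1
F5 | step 15 | methyl 5-({(3S,6E)-3,7-dimethyl-9-[(S)-2,6,6-trimethylcyclohex-2-en-1-yl]non-6-en-1-yn-3-yl}oxy)furan-2-carboxylate | CC1=CCCC(C)(C)[C@@H]1CC/C(C)=C/CC[C@@](Oc1ccc(o1)C(=O)OC)(C)C#C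
F6 | step 15 | methyl 5-({(3S,6E)-1-iodo-3,7-dimethyl-9-[(S)-2,6,6-trimethylcyclohex-2-en-1-yl]non-6-en-1-yn-3-yl}oxy)furan-2-carboxylate | CC1=CCCC(C)(C)[C@@H]1CC/C(C)=C/CC[C@@](Oc1ccc(o1)C(=O)OC)(C)C#CI
F7 | step 15 | methyl 5-({(1Z,3S,6E)-1-iodo-3,7-dimethyl-9-[(S)-2,6,6-trimethylcyclohex-2-en-1-yl]nona-1,6-dien-3-yl}oxy)furan-2-carboxylate | CC1=CCCC(C)(C)[C@@H]1CC/C(C)=C/CC[C@@](Oc1ccc(o1)C(=O)OC)(C)/C=C\I
F8 | step 10 | (S)-1,5,5-trimethyl-6-[(E)-3-methyloct-3-en-7-yn-1-yl]cyclohex-1-ene | CC1=CCCC(C)(C)[C@@H]1CC/C(C)=C/CCC#C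
F9 | step 10 | (2E,6E)-3,7-dimethyl-9-[(S)-2,6,6-trimethylcyclohex-2-en-1-yl]nona-2,6-dien-1-ol | CC1=CCCC(C)(C)[C@@H]1CC/C(C)=C/CC/C(C)=C/CO
F10 | step 10 | {(2S,3S)-3-methyl-3-[(E)-4-methyl-6-[(S)-2,6,6-trimethylcyclohex-2-en-1-yl]hex-3-en-1-yl]oxiran-2-yl}methanol | CC1=CCCC(C)(C)[C@@H]1CC/C(C)=C/CC[C@]2(C)O[C@H]2CO
F11 | step 10 | (2S,3R)-3-(chloromethyl)-2-methyl-2-[(E)-4-methyl-6-[(S)-2,6,6-trimethylcyclohex-2-en-1-yl]hex-3-en-1-yl]oxirane | CC1=CCCC(C)(C)[C@@H]1CC/C(C)=C/CC[C@]2(C)O[C@H]2CCl
F12 | step 6 | (S)-6-[(E)-4-iodo-3-methylbut-3-en-1-yl]-1,5,5-trimethylcyclohex-1-ene | CC1=CCCC(C)(C)[C@@H]1CC/C(C)=C/I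
F13 | step 2 | (R)-2,4,4-trimethylcyclohex-2-en-1-yl acetate | CC1=CC(C)(C)CC[C@H]1OC(C)=O
F14 | step 2 | 2-[(S)-2,6,6-trimethylcyclohex-2-en-1-yl]acetic acid | CC1=CCCC(C)(C)[C@@H]1CC(=O)O
A1 | alternative 1 | (S)-2-[2-(tert-butyldimethylsilyloxy)ethyl]-2-methyl-6-(triisopropylsilyloxy)-2H-chromene | CC(C)(C)[Si](C)(C)OCC[C@@]1(C)C=Cc2cc(O[Si](C(C)C)(C(C)C)C(C)C)ccc2O1
A2 | alternative 1 | (S)-tert-butyldimethyl({3-methyl-3-[4-(triisopropylsilyloxy)phenoxy]pent-4-yn-1-yl}oxy)silane | CC(C)(C)[Si](C)(C)OCC[C@@](Oc1ccc(O[Si](C(C)C)(C(C)C)C(C)C)cc1)(C)C#C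
A3 | alternative 2 | methyl (E)-2-acetyl-5-methyl-7-(phenylsulfonyl)-7-[(S)-2,6,6-trimethylcyclohex-2-en-1-yl]hept-4-enoate | CC1=CCCC(C)(C)[C@@H]1C(S(=O)(=O)c1ccccc1)C/C(C)=C/CC(C(C)=O)C(=O)OC
A4 | alternative 2 | (E)-4-chloro-3-methylbut-2-en-1-yl acetate | CC(=O)OC/C=C(\C)CCl
A5 | alternative 3 | (S)-α-cyclogeranyl phenyl sulfone, (S)-({[2,6,6-trimethylcyclohex-2-en-1-yl]methyl}sulfonyl)benzene | CC1=CCCC(C)(C)[C@@H]1CS(=O)(=O)c1ccccc1
A6 | alternative 2 | (E)-6-methyl-8-[(S)-2,6,6-trimethylcyclohex-2-en-1-yl]oct-5-en-2-one | CC1=CCCC(C)(C)[C@@H]1CC/C(C)=C/CCC(C)=O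
A7 | alternative 3 | geranyl phenyl sulfone, (E)-[(3,7-dimethylocta-2,6-dien-1-yl)sulfonyl]benzene | CC(C)=CCC/C(C)=C/CS(=O)(=O)c1ccccc1
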